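**Plan**

1. Labels: butene chain C1(=C2)–C3H(C4H3); ring A is the chromene on C1, ring B the chromene on C3, O7 the methoxy oxygen of ring B beside the carbon that carries C3.
2. Enabling feature: O7 lies ortho to the stereocentre C3, so ring B can be unmasked as an ortho-quinone methide with C3 (carrying methyl C4) as the methide carbon; this O7=C–C=C3 oxadiene takes C2 of an electron-rich alkene at C3 and returns O7 to C1.
3. Cuts: the C1=C2 alkene goes back to a C1 ketone and the O7 methyl ether to a phenol; ketone and phenol are tied together as a chroman ketal, which is cut at C2–C3 and O7–C1 into a ring B hydroxybenzyl alcohol and a ring A 1-methoxyvinyl arene; both come from one 6-acetylchromene, cut at its aryl–acetyl bond.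
4. Forward: acetylation of the chromene, division into the two partners, an oxa-[4+2] that joins the chain and closes one temporary dihydropyran ring, then ketal opening, O7-methylation, ketone reduction and dehydration.
5. Stereochemistry: C3 is the only stereocentre and is set in the cycloaddition by a chiral phosphoric acid; the (E) alkene comes from the final elimination.

Key step: step 6

Assumption: the route is written for the phosphoric acid antipode that gives the (4S) adduct; the sense of induction would be checked on the first run.

**Step 1**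
Reactants: 1 7-methoxy-2,2-dimethyl-2H-chromene (precocene 1); 2 acetic anhydride
Product: 3 1-(7-methoxy-2,2-dimethyl-2H-chromen-6-yl)ethan-1-one
Conditions: Ac2O (1.5 equiv), Sc(OTf)3 (10 mol %), MeNO2, 0 °C to rt
Reagents that add atoms: acetic anhydride (2), CC(=O)OC(C)=O
Why: Friedel–Crafts acylation, in which C6 (para to the ring oxygen, ortho to the methoxy group, unhindered) should be preferred over C8, wedged between two oxygens, and over the alkene carbon C3, which is also activated but sits beside the quaternary C2; a catalytic metal triflate with acetic acid as the only by-product keeps strong protic acid away from the chromene.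

**Step 2**
Reactants: 3 1-(7-methoxy-2,2-dimethyl-2H-chromen-6-yl)ethan-1-one
Product: 4 1-(7-hydroxy-2,2-dimethyl-2H-chromen-6-yl)ethan-1-one
Conditions: NaSEt (3 equiv), DMF, 110 °C; then cold aq. HCl to pH 5
Reagents that add atoms: none
Why: SN2 O-demethylation by thiolate, favoured because the departing phenoxide is conjugated to the ortho acetyl group, while the ring ether is a tertiary centre closed to SN2 attack and the non-acidic medium leaves the chromene double bond alone.

**Step 3**
Reactants: 4 1-(7-hydroxy-2,2-dimethyl-2H-chromen-6-yl)ethan-1-one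
Product: 5 rac-6-(1-hydroxyethyl)-2,2-dimethyl-2H-chromen-7-ol
Conditions: NaBH4, THF/MeOH, 0 °C; aq. NH4Cl work-up; used at once
Reagents that add atoms: none
Why: Borohydride reduction of the aryl ketone at low temperature should stop at the benzylic alcohol without elimination to the quinone methide and over-reduction; the racemate suffices because this centre is flattened and reset in step 6.

**Step 4**
Reactants: 3 1-(7-methoxy-2,2-dimethyl-2H-chromen-6-yl)ethan-1-one; 6 trimethyl orthoformate
Product: 7 6-(1,1-dimethoxyethyl)-7-methoxy-2,2-dimethyl-2H-chromene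
Conditions: HC(OMe)3 (5 equiv), MeOH, (+)-camphor-10-sulfonic acid (2 mol %), rt; Et3N quench
Reagents that add atoms: trimethyl orthoformate (6), COC(OC)OC; methanol, CO
Why: Acid-catalysed ketalisation driven to completion by the orthoformate as water scavenger, at an acid loading and temperature at which methanol should not add to the chromene double bond.

**Step 5**
Reactants: 7 6-(1,1-dimethoxyethyl)-7-methoxy-2,2-dimethyl-2H-chromene
Product: 8 7-methoxy-6-(1-methoxyethenyl)-2,2-dimethyl-2H-chromene
Conditions: Me3SiOTf (1.2 equiv), iPr2NEt (1.5 equiv), CH2Cl2, −20 °C to rt; filtration through basic alumina; stored cold over a trace of Et3N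
Reagents that add atoms: none
Why: Silyl-triflate-mediated elimination of methanol from a ketal, in which Me3SiOTf ionises one methoxy group to the aryl-stabilised oxocarbenium ion and the hindered amine removes a methyl proton, so the acid-labile enol ether is formed and kept under basic conditions throughout.

**Step 6**
Reactants: 5 rac-6-(1-hydroxyethyl)-2,2-dimethyl-2H-chromen-7-ol; 8 7-methoxy-6-(1-methoxyethenyl)-2,2-dimethyl-2H-chromene (2 equiv)
Product: 10 (4S)-2-methoxy-2-(7-methoxy-2,2-dimethyl-2H-chromen-6-yl)-4,8,8-trimethyl-3,4-dihydro-2H,8H-pyrano[3,2-g]chromene (both configurations at the ketal carbon), via ortho-quinone methide 9 (not isolated)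
Conditions: 3,3'-bis(2,4,6-triisopropylphenyl)-1,1'-binaphthyl-2,2'-diyl hydrogen phosphate (10 mol %; antipode chosen for the (4S) adduct), 4 Å molecular sieves, toluene, −20 °C to 0 °C, 5 added slowly to 8 and the acid; Et3N quench
Reagents that add atoms: none
Why: The phosphoric acid protonates the benzylic hydroxyl of 5 and water leaves (taken up by the sieves) to give the planar (E)-ortho-quinone methide 9, which stays hydrogen-bonded or ion-paired to the chiral phosphate through O7, so the configuration of racemic 5 is erased. The CH2 terminus of vinyl ether 8 (C2) then attacks the methide carbon C3, and the developing oxocarbenium carbon C1, stabilised by its methoxy group and by electron-rich ring A, is captured by O7; the closest known reaction type is the chiral-phosphoric-acid-catalysed inverse-electron-demand oxa-Diels–Alder reaction of in situ ortho-quinone methides with enol ethers, enamides and styrenes. The one new ring, the dihydropyran of the chroman ketal, closes as an asynchronous [4+2] cycloaddition whose second bond forms by 6-exo-trig attack of the phenolic oxygen on the C1=O+Me oxocarbenium ion. The stereocentre C3 (C4 of the chroman) is set by the catalyst, whose triisopropylphenyl groups shield one face of the bound quinone methide; the ketal carbon is not controlled and need not be, because it becomes the ketone in step 7. The step needs facial selectivity at C3, regioselectivity and chemoselectivity: the regiochemistry follows from the polarity match of nucleophilic C2 with electrophilic C3, the terminal oxygen-substituted alkene of 8 is far more nucleophilic and less hindered than the internal chromene double bonds (whose C3 is flanked by the quaternary C2), and slow addition of 5 into an excess of 8 keeps the quinone methide from adding to itself or to the phenol 5.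

**Step 7**
Reactants: 10 (4S)-2-methoxy-2-(7-methoxy-2,2-dimethyl-2H-chromen-6-yl)-4,8,8-trimethyl-3,4-dihydro-2H,8H-pyrano[3,2-g]chromene
Product: 12 (3S)-3-(7-hydroxy-2,2-dimethyl-2H-chromen-6-yl)-1-(7-methoxy-2,2-dimethyl-2H-chromen-6-yl)butan-1-one, via cyclic hemiketal 11 (not isolated)
Conditions: pyridinium p-toluenesulfonate (10 mol %), acetone/H2O 10:1, rt
Reagents that add atoms: water, O
Why: Hydrolysis of a mixed aryl ketal through the oxocarbenium ion stabilised by ring A, the hemiketal then opening to the conjugated aryl ketone; any 4H-chromene formed from 10 by loss of methanol hydrolyses to the same product, and C3, being β to the carbonyl and not enolisable, keeps its configuration.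

**Step 8**
Reactants: 12 (3S)-3-(7-hydroxy-2,2-dimethyl-2H-chromen-6-yl)-1-(7-methoxy-2,2-dimethyl-2H-chromen-6-yl)butan-1-one
Product: 13 (3S)-1,3-bis(7-methoxy-2,2-dimethyl-2H-chromen-6-yl)butan-1-one
Conditions: MeI (3 equiv), K2CO3 (3 equiv), DMF, rt
Reagents that add atoms: iodomethane, CI
Why: Williamson ether synthesis on the phenoxide, with carbonate too weak a base to enolise the ketone for C-methylation and any closed hemiketal form drained through the open phenoxide.

**Step 9**
Reactants: 13 (3S)-1,3-bis(7-methoxy-2,2-dimethyl-2H-chromen-6-yl)butan-1-one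
Product: 14 (3S)-1,3-bis(7-methoxy-2,2-dimethyl-2H-chromen-6-yl)butan-1-ol (both C1 epimers)
Conditions: NaBH4, THF/MeOH, 0 °C to rt
Reagents that add atoms: none
Why: Borohydride reduction of the aryl ketone; the carbinol centre C1 forms as a mixture of epimers, which is irrelevant because C1 becomes sp2 in step 10.

**Step 10**
Reactants: 14 (3S)-1,3-bis(7-methoxy-2,2-dimethyl-2H-chromen-6-yl)butan-1-ol
Product: 16 6,6'-[(1E,3S)-but-1-ene-1,3-diyl]bis(7-methoxy-2,2-dimethyl-2H-chromene), via sulfamate ester 15 (not isolated)
Conditions: methyl N-(triethylammoniosulfonyl)carbamate (Burgess reagent, 1.5 equiv), toluene, rt then 60 °C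
Reagents that add atoms: none
Why: Burgess dehydration, in which the alcohol forms the sulfamate ester and this undergoes syn elimination with a hydrogen of C2, the only β-carbon bearing hydrogen, to give the conjugated (E)-styrene (aryl and alkyl anti in the transition state); the neutral medium avoids a free C1 cation and acid at the chromene double bonds, and C3 is not touched.

**Compound list**

1 | 7-methoxy-2,2-dimethyl-2H-chromene (precocene 1) | COc1ccc2c(c1)OC(C)(C)C=C2 | starting material
2 | acetic anhydride | CC(=O)OC(C)=O | starting material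
3 | 1-(7-methoxy-2,2-dimethyl-2H-chromen-6-yl)ethan-1-one | CC(=O)c1cc2c(cc1OC)OC(C)(C)C=C2 | intermediate
4 | 1-(7-hydroxy-2,2-dimethyl-2H-chromen-6-yl)ethan-1-one | CC(=O)c1cc2c(cc1O)OC(C)(C)C=C2 | intermediate
5 | rac-6-(1-hydroxyethyl)-2,2-dimethyl-2H-chromen-7-ol | CC(O)c1cc2c(cc1O)OC(C)(C)C=C2 | intermediate
6 | trimethyl orthoformate | COC(OC)OC | starting material
7 | 6-(1,1-dimethoxyethyl)-7-methoxy-2,2-dimethyl-2H-chromene | CC(OC)(OC)c1cc2c(cc1OC)OC(C)(C)C=C2 | intermediate
8 | 7-methoxy-6-(1-methoxyethenyl)-2,2-dimethyl-2H-chromene | C=C(OC)c1cc2c(cc1OC)OC(C)(C)C=C2 | intermediate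
9 | (6E)-6-ethylidene-2,2-dimethyl-2H-chromen-7(6H)-one (ortho-quinone methide) | C/C=C1\C=C2C=CC(C)(C)OC2=CC1=O | intermediate (not isolated)
10 | (4S)-2-methoxy-2-(7-methoxy-2,2-dimethyl-2H-chromen-6-yl)-4,8,8-trimethyl-3,4-dihydro-2H,8H-pyrano[3,2-g]chromene, ketal carbon either way | C[C@H]1CC(OC)(c2cc3c(cc2OC)OC(C)(C)C=C3)Oc2cc3c(cc21)C=CC(C)(C)O3 | intermediate
11 | (4S)-2-(7-methoxy-2,2-dimethyl-2H-chromen-6-yl)-4,8,8-trimethyl-3,4-dihydro-2H,8H-pyrano[3,2-g]chromen-2-ol (cyclic hemiketal) | C[C@H]1CC(O)(c2cc3c(cc2OC)OC(C)(C)C=C3)Oc2cc3c(cc21)C=CC(C)(C)O3 | intermediate (not isolated)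
12 | (3S)-3-(7-hydroxy-2,2-dimethyl-2H-chromen-6-yl)-1-(7-methoxy-2,2-dimethyl-2H-chromen-6-yl)butan-1-one | C[C@@H](CC(=O)c1cc2c(cc1OC)OC(C)(C)C=C2)c1cc2c(cc1O)OC(C)(C)C=C2 | intermediate
13 | (3S)-1,3-bis(7-methoxy-2,2-dimethyl-2H-chromen-6-yl)butan-1-one | C[C@@H](CC(=O)c1cc2c(cc1OC)OC(C)(C)C=C2)c1cc2c(cc1OC)OC(C)(C)C=C2 | intermediate
14 | (3S)-1,3-bis(7-methoxy-2,2-dimethyl-2H-chromen-6-yl)butan-1-ol, both C1 epimers | C[C@@H](CC(O)c1cc2c(cc1OC)OC(C)(C)C=C2)c1cc2c(cc1OC)OC(C)(C)C=C2 | intermediate
15 | triethylammonium salt of methyl N-{[(3S)-1,3-bis(7-methoxy-2,2-dimethyl-2H-chromen-6-yl)butoxy]sulfonyl}carbamate (sulfamate ester) | C[C@@H](CC(OS(=O)(=O)[N-]C(=O)OC)c1cc2c(cc1OC)OC(C)(C)C=C2)c1cc2c(cc1OC)OC(C)(C)C=C2.CC[NH+](CC)CC | intermediate (not isolated)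
16 | 6,6'-[(1E,3S)-but-1-ene-1,3-diyl]bis(7-methoxy-2,2-dimethyl-2H-chromene) | COc1cc2c(cc1/C=C/[C@H](C)c1cc3c(cc1OC)OC(C)(C)C=C3)C=CC(C)(C)O2 | target

**Step count**

Total: 10 steps. Longest linear sequence: 8 steps (1, 2, 3, 6, 7, 8, 9, 10; the branch through steps 4 and 5 is equally long).

**Steps most likely to fail**

Step 6. The water released on forming the quinone methide, together with the acid, may hydrolyse vinyl ether 8 back to ketone 3 faster than the cycloaddition. The quinone methide may also add to itself or to phenol 5. The facial selectivity may be low because the enol ether has no hydrogen-bond donor to fix it to the phosphate. The fallback sets out from 3 and 5 and comes back at 12; it also makes steps 4 and 5 unnecessary. Ketone 3 is condensed with NH2OH·HCl and pyridine in ethanol to (E)-1-(7-methoxy-2,2-dimethyl-2H-chromen-6-yl)ethan-1-one oxime F1. With Ac2O and Fe powder in toluene/AcOH at 70 °C this is O-acetylated to the O-acetyl oxime F2 (not isolated) and reductively N-acetylated to N-[1-(7-methoxy-2,2-dimethyl-2H-chromen-6-yl)ethenyl]acetamide F3. This enamide takes the place of 8 in the same phosphoric-acid-catalysed cycloaddition with 5 (through 9), using whichever antipode of the acid furnishes the drawn configuration. Its N–H binds the phosphoryl oxygen while the quinone methide is held by the acidic P–OH, the two-point arrangement on which the best-established enantioselective versions of this reaction rest, and it resists hydrolysis far better than 8. The adduct, N-[(4S)-2-(7-methoxy-2,2-dimethyl-2H-chromen-6-yl)-4,8,8-trimethyl-3,4-dihydro-2H,8H-pyrano[3,2-g]chromen-2-yl]acetamide F4, is then cleaved with dilute HCl in THF/water to acetamide and hydroxy ketone 12.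

Step 1. Acid-induced dimerisation of the chromene, or acylation at the C3=C4 double bond instead of C6, may consume the starting material. The fallback sets out from 1 and comes back at 3. Vilsmeier–Haack formylation (POCl3, DMF, 0 °C to 60 °C) uses a weaker electrophile in a buffered medium and should give the aryl iminium chloride F5. Aqueous NaOAc work-up hydrolyses it to 7-methoxy-2,2-dimethyl-2H-chromene-6-carbaldehyde F6. MeMgBr in THF at 0 °C then gives rac-1-(7-methoxy-2,2-dimethyl-2H-chromen-6-yl)ethan-1-ol F7, and MnO2 in CH2Cl2 at rt oxidises this benzylic alcohol to ketone 3.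

Step 10. The electron-rich benzylic sulfamate may ionise before the syn elimination; the ion pair can then collapse to the N-benzyl carbamate, alkylate ring B to an indane, or erode the E/Z ratio. The fallback sets out from 13 and comes back at 16, passing over steps 9 and 10 and never placing a cation on C1. KN(SiMe3)2 in THF at −78 °C forms the (Z)-enolate of the aryl ketone, and PhNTf2 traps it as (1Z,3S)-1,3-bis(7-methoxy-2,2-dimethyl-2H-chromen-6-yl)but-1-en-1-yl trifluoromethanesulfonate F8. Reduction with HCO2H and Et3N in DMF at 60 °C, catalysed by zerovalent palladium formed from Pd(OAc)2 and PPh3, replaces the triflate by hydrogen with retention of the alkene geometry and should give the (E)-alkene 16.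

**Further compounds**

F1 | step 6 | (E)-1-(7-methoxy-2,2-dimethyl-2H-chromen-6-yl)ethan-1-one oxime | C/C(=N\O)c1cc2c(cc1OC)OC(C)(C)C=C2
F2 | step 6 | (E)-1-(7-methoxy-2,2-dimethyl-2H-chromen-6-yl)ethan-1-one O-acetyl oxime (not isolated) | C/C(=N\OC(C)=O)c1cc2c(cc1OC)OC(C)(C)C=C2
F3 | step 6 | N-[1-(7-methoxy-2,2-dimethyl-2H-chromen-6-yl)ethenyl]acetamide | C=C(NC(C)=O)c1cc2c(cc1OC)OC(C)(C)C=C2
F4 | step 6 | N-[(4S)-2-(7-methoxy-2,2-dimethyl-2H-chromen-6-yl)-4,8,8-trimethyl-3,4-dihydro-2H,8H-pyrano[3,2-g]chromen-2-yl]acetamide | C[C@H]1CC(NC(C)=O)(c2cc3c(cc2OC)OC(C)(C)C=C3)Oc2cc3c(cc21)C=CC(C)(C)O3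
F5 | step 1 | N-[(7-methoxy-2,2-dimethyl-2H-chromen-6-yl)methylidene]-N-methylmethanaminium chloride (not isolated) | C[N+](C)=Cc1cc2c(cc1OC)OC(C)(C)C=C2.[Cl-]
F6 | step 1 | 7-methoxy-2,2-dimethyl-2H-chromene-6-carbaldehyde | O=Cc1cc2c(cc1OC)OC(C)(C)C=C2
F7 | step 1 | rac-1-(7-methoxy-2,2-dimethyl-2H-chromen-6-yl)ethan-1-ol | CC(O)c1cc2c(cc1OC)OC(C)(C)C=C2
F8 | step 10 | (1Z,3S)-1,3-bis(7-methoxy-2,2-dimethyl-2H-chromen-6-yl)but-1-en-1-yl trifluoromethanesulfonate | C[C@@H](/C=C(\OS(=O)(=O)C(F)(F)F)c1cc2c(cc1OC)OC(C)(C)C=C2)c1cc2c(cc1OC)OC(C)(C)C=C2
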